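**Retrosynthetic overview**
1. Ring A is a hexasubstituted resorcylate. Its carbons C1 (CO2Me), C2 (OH), C3 (prenyl), C4 (OH), C5 (prenyl) and C6 (CH2CH2-ring B) are C2 to C7 of a methyl 3,5,7-trioxononanoate prenylated at C4 and C6, so ring A is opened at its C1–C6 bond (aldol of chain C2 on the chain C7 ketone).
2. The triketo ester is stored as a diketo-dioxinone. Loss of acetone and capture of methanol release it and install the methyl ester in the flask where the ring closes.
3. The diketo-dioxinone is cut between the prenylated methine (chain C6) and the C7 ketone, giving the dianion of a diprenylated keto-dioxinone and the Weinreb amide of O-silylated phloretic acid. A beta-keto acyl donor is avoided because its acidic methine would quench any dienolate.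
4. The keto-dioxinone comes from 2,2,6-trimethyl-1,3-dioxin-4-one by gamma-acylation with 5-methylhex-4-enoyl chloride (first prenyl unit), then alkylation of the new active methylene with prenyl bromide (second prenyl unit).
5. Ring B is bought with phloretic acid and ring A is the only ring formed (step 7). Fluoride removes the silyl group last, and the target has no stereocentre.

Key step: step 7

Assumption: 5-methylhex-4-enoic acid is taken as a catalogue compound, and the labile methine centres of the open-chain intermediates are carried as mixtures of epimers and enol tautomers.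

**Step 1**
Reactants: 1 phloretic acid
Product: 3 3-(4-hydroxyphenyl)-N-methoxy-N-methylpropanamide, via acyl imidazole 2 (not isolated)
Conditions: carbonyldiimidazole (1.1 equiv), THF, rt; then MeNHOMe·HCl (1.3 equiv), rt
Reagents that add atoms: N,O-dimethylhydroxylamine hydrochloride, CNOC.Cl; 1,1'-carbonyldiimidazole, O=C(n1ccnc1)n1ccnc1 (its imidazolyl group stays only in 2)
Why: Carbonyldiimidazole activation followed by aminolysis is a standard Weinreb amide synthesis, and the carboxylic acid takes up the reagent ahead of the phenol, so ring B needs no protection yet.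

**Step 2**
Reactants: 3 3-(4-hydroxyphenyl)-N-methoxy-N-methylpropanamide
Product: 4 N-methoxy-N-methyl-3-[4-(triisopropylsilyloxy)phenyl]propanamide
Conditions: iPr3SiCl (1.2 equiv), imidazole (2.5 equiv), DMF, rt
Reagents that add atoms: chlorotriisopropylsilane, CC(C)[Si](Cl)(C(C)C)C(C)C
Why: Imidazole-promoted O-silylation of a phenol is routine, and the triisopropylsilyl ether is chosen over a smaller silyl ether because it should outlast lithium amides and carbonate in methanol yet fall cleanly to fluoride.

**Step 3**
Reactants: 5 5-methylhex-4-enoic acid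
Product: 6 5-methylhex-4-enoyl chloride
Conditions: (COCl)2 (1.2 equiv), DMF (cat.), CH2Cl2, 0 °C to rt; concentrate and use crude
Reagents that add atoms: oxalyl chloride, O=C(Cl)C(=O)Cl
Why: Vilsmeier-type chlorination of a carboxylic acid with oxalyl chloride and catalytic DMF runs at or below room temperature, which is mild enough to leave the trisubstituted alkene untouched.

**Step 4**
Reactants: 7 2,2,6-trimethyl-4H-1,3-dioxin-4-one; 6 5-methylhex-4-enoyl chloride
Product: 9 2,2-dimethyl-6-(6-methyl-2-oxohept-5-enyl)-4H-1,3-dioxin-4-one, via lithium dienolate 8 (not isolated)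
Conditions: 7 (2.2 equiv), LiN(SiMe3)2 (2.2 equiv), THF, −78 °C; 6 (1.0 equiv), −78 to −20 °C; 1 M HCl, 0 °C
Reagents that add atoms: LiN(SiMe3)2, [Li+].C[Si](C)(C)[N-][Si](C)(C)C (gives only the lithium of 8; nothing stays in 9)
Why: Vinylogous Claisen-type C-acylation of the dioxinone lithium dienolate takes place at the exocyclic gamma carbon, and the second equivalent of the cheap dienolate absorbs the acidic proton of the product.

**Step 5**
Reactants: 9 2,2-dimethyl-6-(6-methyl-2-oxohept-5-enyl)-4H-1,3-dioxin-4-one; 10 prenyl bromide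
Product: 12 6-(2,10-dimethyl-6-oxoundeca-2,9-dien-5-yl)-2,2-dimethyl-4H-1,3-dioxin-4-one (racemic), via sodium enolate 11 (not isolated)
Conditions: NaH (1.05 equiv), THF, 0 °C; 10 (1.05 equiv), 0 °C to rt
Reagents that add atoms: NaH, [Na+].[H-] (gives only the sodium of 11; nothing stays in 12)
Why: This is an active methylene alkylation (SN2) at the carbon flanked by dioxinone C6 and the ketone, where the soft allylic bromide favours carbon over oxygen, one equivalent of base and halide limits a second alkylation, and the new stereocentre is formed racemic and erased in step 7.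

**Step 6**
Reactants: 12 6-(2,10-dimethyl-6-oxoundeca-2,9-dien-5-yl)-2,2-dimethyl-4H-1,3-dioxin-4-one; 4 N-methoxy-N-methyl-3-[4-(triisopropylsilyloxy)phenyl]propanamide
Product: 14 2,2-dimethyl-6-{9-methyl-4-(3-methylbut-2-enyl)-3,5-dioxo-1-[4-(triisopropylsilyloxy)phenyl]dec-8-en-6-yl}-4H-1,3-dioxin-4-one (mixture of epimers and enol tautomers), via dilithium dianion 13 (not isolated)
Conditions: LiN(iPr)2 (LDA, 2.3 equiv), THF, −78 to −40 °C; 4 (0.9 equiv), −40 to −10 °C; AcOH, −78 °C; rapid chromatography
Reagents that add atoms: LiN(iPr)2, [Li+].CC(C)[N-]C(C)C (gives only the lithium of 13; nothing stays in 14)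
Why: In this beta-dicarbonyl dianion acylation the second, less stabilised carbanion at the ketone alpha' methylene is the more nucleophilic site and takes the acyl group of the Weinreb amide, which transfers only once, while the two methine centres form as an inconsequential mixture.

**Step 7**
Reactants: 14 2,2-dimethyl-6-{9-methyl-4-(3-methylbut-2-enyl)-3,5-dioxo-1-[4-(triisopropylsilyloxy)phenyl]dec-8-en-6-yl}-4H-1,3-dioxin-4-one
Product: 18 methyl 2,4-dihydroxy-3,5-bis(3-methylbut-2-enyl)-6-{2-[4-(triisopropylsilyloxy)phenyl]ethyl}benzoate, via acylketene 15 (not isolated), via triketo ester 16 (not isolated), via cyclic aldol 17 (not isolated)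
Conditions: MeOH (20 equiv), PhMe, 110 °C, sealed tube, argon; then Cs2CO3 (3 equiv), MeOH, 0 °C to rt; then 1 M HCl to pH 3, 0 °C
Reagents that add atoms: methanol, CO
Why: Heating expels acetone from the dioxinone in a retro-hetero-Diels–Alder reaction, and the large excess of methanol takes up acylketene 15 as beta-keto ester 16 before its own enol oxygen can close a 2-pyranone. Cs2CO3 then ionises the only unsubstituted active methylene, chain C2, which attacks the C7 ketone in a 6-exo-trig aldol closure (enolendo through the C3 enolate or enolexo through the ester enolate, both allowed for a six-membered ring) and so makes the C1–C6 bond of ring A in 17. E1cB loss of water, completed by the brief acid stage, and enolisation of the two remaining ketones give arene 18; the closest known reaction type is this same thermolysis, alcohol capture and carbonate-mediated aldol aromatisation of diketo-dioxinones to resorcylates, here asked to deliver a hexasubstituted ring. The methine centres of 14 to 17 and the carbinol carbon of 17 all end as sp2 carbons, so no stereocontrol is needed. Closure from C2 must win over three alternatives: Claisen attack of C6 on the ester gives a trione with a quaternary prenylated carbon that cannot aromatise and can reopen in basic methanol, aldol attack of C8 on the C3 ketone would also end in an arene but needs a carbanion held by one carbonyl only and is beyond carbonate, and attack of C4 or C6 on a ketone would close four-membered rings. The acid stage is kept cold and dilute because an ortho-prenyl phenol closes to a chroman in strong acid, and the triisopropylsilyl ether should pass through all three stages.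

**Step 8**
Reactants: 18 methyl 2,4-dihydroxy-3,5-bis(3-methylbut-2-enyl)-6-{2-[4-(triisopropylsilyloxy)phenyl]ethyl}benzoate
Product: 19 methyl 2,4-dihydroxy-6-[2-(4-hydroxyphenyl)ethyl]-3,5-bis(3-methylbut-2-enyl)benzoate
Conditions: Bu4NF (1.1 equiv), AcOH (1.1 equiv), THF, 0 °C
Reagents that add atoms: none
Why: Fluoride-mediated desilylation of an aryl silyl ether is fast, and the acetic acid buffer keeps the resorcylate ester, the free phenols and both prenyl groups out of strongly basic or acidic conditions.

**Compound list**
1 | phloretic acid, 3-(4-hydroxyphenyl)propanoic acid | OC(=O)CCc1ccc(O)cc1 | starting material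
2 | 3-(4-hydroxyphenyl)-1-(imidazol-1-yl)propan-1-one (acyl imidazole) | O=C(CCc1ccc(O)cc1)n1ccnc1 | intermediate
3 | 3-(4-hydroxyphenyl)-N-methoxy-N-methylpropanamide | CON(C)C(=O)CCc1ccc(O)cc1 | intermediate
4 | N-methoxy-N-methyl-3-[4-(triisopropylsilyloxy)phenyl]propanamide | CON(C)C(=O)CCc1ccc(O[Si](C(C)C)(C(C)C)C(C)C)cc1 | intermediate
5 | 5-methylhex-4-enoic acid | CC(C)=CCCC(=O)O | starting material
6 | 5-methylhex-4-enoyl chloride | CC(C)=CCCC(=O)Cl | intermediate
7 | 2,2,6-trimethyl-4H-1,3-dioxin-4-one | CC1=CC(=O)OC(C)(C)O1 | starting material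
8 | lithium 2,2-dimethyl-6-methylidene-1,3-dioxin-4-olate (lithium dienolate of 7) | [Li+].[O-]C1=CC(=C)OC(C)(C)O1 | intermediate
9 | 2,2-dimethyl-6-(6-methyl-2-oxohept-5-enyl)-4H-1,3-dioxin-4-one | CC1(C)OC(=CC(=O)O1)CC(=O)CCC=C(C)C | intermediate
10 | prenyl bromide, 1-bromo-3-methylbut-2-ene | CC(C)=CCBr | starting material
11 | sodium 1-(2,2-dimethyl-4-oxo-1,3-dioxin-6-yl)-6-methylhepta-1,5-dien-2-olate (sodium enolate of 9) | [Na+].CC1(C)OC(=CC(=O)O1)C=C([O-])CCC=C(C)C | intermediate
12 | 6-(2,10-dimethyl-6-oxoundeca-2,9-dien-5-yl)-2,2-dimethyl-4H-1,3-dioxin-4-one (racemic) | CC1(C)OC(=CC(=O)O1)C(CC=C(C)C)C(=O)CCC=C(C)C | intermediate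
13 | dilithium dianion of 12 (extended dioxinone dienolate plus ketone alpha' enolate) | [Li+].[Li+].[O-]C1=CC(OC(C)(C)O1)=C(CC=C(C)C)C([O-])=CCC=C(C)C | intermediate
14 | 2,2-dimethyl-6-{9-methyl-4-(3-methylbut-2-enyl)-3,5-dioxo-1-[4-(triisopropylsilyloxy)phenyl]dec-8-en-6-yl}-4H-1,3-dioxin-4-one (mixture of epimers and enol tautomers) | CC1(C)OC(=CC(=O)O1)C(CC=C(C)C)C(=O)C(CC=C(C)C)C(=O)CCc1ccc(O[Si](C(C)C)(C(C)C)C(C)C)cc1 | intermediate
15 | 4,6-bis(3-methylbut-2-enyl)-3,5,7-trioxo-9-[4-(triisopropylsilyloxy)phenyl]non-1-en-1-one (acylketene) | O=C=CC(=O)C(CC=C(C)C)C(=O)C(CC=C(C)C)C(=O)CCc1ccc(O[Si](C(C)C)(C(C)C)C(C)C)cc1 | intermediate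
16 | methyl 4,6-bis(3-methylbut-2-enyl)-3,5,7-trioxo-9-[4-(triisopropylsilyloxy)phenyl]nonanoate (mixture of epimers) | COC(=O)CC(=O)C(CC=C(C)C)C(=O)C(CC=C(C)C)C(=O)CCc1ccc(O[Si](C(C)C)(C(C)C)C(C)C)cc1 | intermediate
17 | methyl 2-hydroxy-3,5-bis(3-methylbut-2-enyl)-4,6-dioxo-2-{2-[4-(triisopropylsilyloxy)phenyl]ethyl}cyclohexane-1-carboxylate (mixture of diastereomers) | COC(=O)C1C(=O)C(CC=C(C)C)C(=O)C(CC=C(C)C)C1(O)CCc1ccc(O[Si](C(C)C)(C(C)C)C(C)C)cc1 | intermediate
18 | methyl 2,4-dihydroxy-3,5-bis(3-methylbut-2-enyl)-6-{2-[4-(triisopropylsilyloxy)phenyl]ethyl}benzoate | COC(=O)c1c(O)c(CC=C(C)C)c(O)c(CC=C(C)C)c1CCc1ccc(O[Si](C(C)C)(C(C)C)C(C)C)cc1 | intermediate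
19 | methyl 2,4-dihydroxy-6-[2-(4-hydroxyphenyl)ethyl]-3,5-bis(3-methylbut-2-enyl)benzoate | COC(=O)c1c(O)c(CC=C(C)C)c(O)c(CC=C(C)C)c1CCc1ccc(O)cc1 | target

**Step count**
Total steps: 8. Longest linear sequence: 6 (steps 3, 4, 5, 6, 7, 8). Steps 1 and 2 form the convergent branch that joins at step 6.

**Steps most likely to fail**

Step 7. Ring closure onto the crowded C7 ketone may be outrun by two processes. One is methanolytic retro-Claisen cleavage of the two poorly enolised 2-substituted 1,3-diketone units. The other is lactonisation of an enol oxygen onto the ester or the ketene.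

The fallback sets out from 14 and comes back at 19. Compound 14 is treated with Et3N in CH2Cl2 at rt with no methanol present, so the dioxinone stays closed. Its own C5 carbon, through the gamma-deprotonated dienolate, then adds to the same ketone. Loss of water should give the acetonide-bridged resorcylate 7-hydroxy-2,2-dimethyl-6,8-bis(3-methylbut-2-enyl)-5-{2-[4-(triisopropylsilyloxy)phenyl]ethyl}-4H-1,3-benzodioxin-4-one F1. The ester is unmasked only after the arene exists. NaOMe in MeOH at 60 °C should open the aryl ester to the methyl ester, release acetone and strip the silyl ether, giving 19 directly.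

Step 6. Acyl transfer from the Weinreb amide to a hindered secondary carbanion may be too slow, so that proton transfer returns both partners.

The fallback sets out from 4 and 12 and comes back at 14. Amide 4 is reduced with iBu2AlH (THF, −78 °C) to 3-[4-(triisopropylsilyloxy)phenyl]propanal F2. Dianion 13, made from 12 as before, adds to this far more electrophilic carbonyl at −78 °C. The aldol addition should give 6-{3-hydroxy-9-methyl-4-(3-methylbut-2-enyl)-5-oxo-1-[4-(triisopropylsilyloxy)phenyl]dec-8-en-6-yl}-2,2-dimethyl-4H-1,3-dioxin-4-one F3 as a mixture of diastereomers. Dess–Martin periodinane in CH2Cl2 then oxidises the carbinol to the ketone of 14.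

Step 5. Site control may be lost through O-alkylation of the delocalised enolate or a second alkylation at the same carbon after proton exchange.

The fallback sets out from 7 and comes back at 12, with the two bond formations in reverse order. Dienolate 8, generated with LiN(iPr)2 in THF–DMPU at −78 °C, is alkylated by 10 at its exocyclic carbon to give 2,2-dimethyl-6-(4-methylpent-3-enyl)-4H-1,3-dioxin-4-one F4. LiN(SiMe3)2 converts two equivalents of it into lithium 2,2-dimethyl-6-(4-methylpent-3-enylidene)-1,3-dioxin-4-olate F5. Acid chloride 6 acylates this dienolate at the gamma carbon to give 12, so no active methine is ever exposed to an alkyl halide.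

**Further compounds**
F1 | step 7 | 7-hydroxy-2,2-dimethyl-6,8-bis(3-methylbut-2-enyl)-5-{2-[4-(triisopropylsilyloxy)phenyl]ethyl}-4H-1,3-benzodioxin-4-one | CC1(C)OC(=O)c2c(O1)c(CC=C(C)C)c(O)c(CC=C(C)C)c2CCc1ccc(O[Si](C(C)C)(C(C)C)C(C)C)cc1
F2 | step 6 | 3-[4-(triisopropylsilyloxy)phenyl]propanal | O=CCCc1ccc(O[Si](C(C)C)(C(C)C)C(C)C)cc1
F3 | step 6 | 6-{3-hydroxy-9-methyl-4-(3-methylbut-2-enyl)-5-oxo-1-[4-(triisopropylsilyloxy)phenyl]dec-8-en-6-yl}-2,2-dimethyl-4H-1,3-dioxin-4-one (mixture of diastereomers) | CC1(C)OC(=CC(=O)O1)C(CC=C(C)C)C(=O)C(CC=C(C)C)C(O)CCc1ccc(O[Si](C(C)C)(C(C)C)C(C)C)cc1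
F4 | step 5 | 2,2-dimethyl-6-(4-methylpent-3-enyl)-4H-1,3-dioxin-4-one | CC1(C)OC(=CC(=O)O1)CCC=C(C)C
F5 | step 5 | lithium 2,2-dimethyl-6-(4-methylpent-3-enylidene)-1,3-dioxin-4-olate | [Li+].[O-]C1=CC(=CCC=C(C)C)OC(C)(C)O1
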